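## Structural features

The target is an open-chain 1,3-diarylpropan-1-one. Ring A (a benzene ring with the ketone at C1, a free hydroxyl at C2 and a geranyl ether at C4) and ring B (a 4-hydroxyphenyl group) are joined through C(=O)–CH(OH)–CH2, with no ring fusion and no further ring. The only stereocentre is the carbinol carbon between the ketone and the benzylic methylene; it is R and has no stereogenic neighbour, so its configuration must come from an absolute source. The fragile elements are the α-ketol, which loses configuration or undergoes acyloin transposition through its enediol under base, and the geranyl ether, an allylic aryl ether with two trisubstituted alkenes that excludes hydrogenation, zerovalent palladium, strong acid and unselective electrophiles or oxidants. Three phenolic oxygens must end up differentiated: O4 of ring A alkylated, the other two free. The real difficulty is therefore to place the geranyl group on exactly one oxygen and to keep an enolisable, enantiopure α-ketol intact beside it, not to build the carbon chain. The key step exploits the fact that ring A, with acyl at C1, hydroxyl at C2 and alkoxy at C4, is the dehydrogenated form of a 6-acyl-3-alkoxycyclohex-2-en-1-one: the enone carbonyl becomes the C2 phenol, the enol ether oxygen becomes O4, and the α′ carbon C6 becomes C1 and can be joined to the ketone carbon by enolate acylation.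

## Logic of the disconnections

20 back to 19. No skeletal bond is cut: the carbinol oxygen and the ring B phenol oxygen are capped as silyl ethers. These are the two hydroxyls that would interfere with the enolate, hydride-base and peracid steps; the ring A phenol does not exist before step 7 and needs no protection. The gain is that every earlier intermediate has a single acidic site. The demand is a final cleavage that is neither basic enough to enolise the α-ketol nor acidic enough to ionise the allylic ether.

19 back to 16 (through 18 and 17). The aromatic sextet of ring A is dismantled: the C5=C6 double bond is exchanged for C5–H and a C6–Se bond. 19 is the phenol tautomer of dienone 18, and 18 is the syn-elimination product of selenoxide 17. The gain is a cyclohexenone ring whose two oxygens differ by construction (ketone and enol ether). The demand is oxidation at selenium in the presence of two trisubstituted alkenes, and elimination towards C5.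

16 back to 14. The C6–Se bond is cut. C6 of 14 is the central carbon of a β-diketone and the only strongly acidic position, so the heteroatom can be placed there without regiochemical doubt. The demand is a selenium electrophile that reacts with an enolate but not with an alkene.

14 back to 4 and 11. The bond between C6 and the ketone carbon is cut. It is the only C–C bond that joins the ring A surrogate to the chiral three-carbon chain with ring B, so the synthesis becomes convergent and the stereocentre arrives ready-made in 11. The demand is regioselective α′ deprotonation of 4, acylation on carbon without over-addition, and no base in the flask strong enough to remove the α-proton of 11.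

4 back to 1 and 2. The bond between the enol ether oxygen and the allylic CH2 is cut. 1 is symmetrical, so mono-O-alkylation has only one regiochemical outcome and the problem of choosing among phenols disappears. The demand is alkylation on oxygen, not carbon, under non-acidic conditions and without allylic transposition.

11 back to 10. Two O–Si bonds are cut. Silylation is placed after amidation so that no silyl ester is formed and then selectively cleaved. The forward step is routine.

10 back to 8. The amide C–N bond is cut. The acid oxidation level is already present, and the N-methoxy-N-methylamide is the acyl cation equivalent that the key step needs. The demand is an activation method that tolerates a free secondary alcohol and a free phenol.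

8 back to 5. The C–O bond at the stereocentre is exchanged for a C–N bond. 5 is a commercial amino acid with the full ring B side chain and the required configuration. The demand is substitution with net retention.

## Other disconnections considered

Alternative 1: The cut goes through two bonds of ring A, C1–C2 and C5–C6 (C1 = acyl-bearing carbon). Ring A would be assembled from the two alkyne carbons of the terminal ynone (4R)-4-(tert-butyldimethylsilyloxy)-5-[4-(tert-butyldimethylsilyloxy)phenyl]pent-1-yn-3-one A2 and the four carbons of 1-methoxy-1,3-bis(trimethylsilyloxy)buta-1,3-diene A3.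
- Forward key step: a [4+2] cycloaddition of A3 to A2 (or its stepwise Michael/aldol equivalent), then loss of methanol and of the trimethylsilyl groups, would give the resorcinol ketone (2R)-2-(tert-butyldimethylsilyloxy)-3-[4-(tert-butyldimethylsilyloxy)phenyl]-1-(2,4-dihydroxyphenyl)propan-1-one A1. In A1 the 4-hydroxyl, the one not tied up in the hydrogen bond to the ketone, would then be geranylated; this would give 19, and the desilylation of step 8 would finish the synthesis.
- In favour: ring A arrives aromatic in A1, so no dehydrogenation is needed and no selenium or peracid meets the geranyl alkenes. The push–pull polarity of A2 and A3 matches the ortho/para placement of the two oxygens. A2 is one step from 11, so the source of chirality is the same.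
- Against: the carbinol proton of A2 is more acidic than that of 11, and a terminal ynone invites conjugate addition and polymerisation. The benzannulation may need Lewis acid or heat and may stop at open-chain or pyranone products. The geranyl group goes onto the resorcinol A1 at the end, which brings back a choice between two phenols, to be made with base beside a silyloxy ketone.
- Comparison: on structure the chosen plan is better, because its ether oxygen is fixed by construction, whereas A1 offers two free hydroxyls on ring A. On mechanism the alternative is the better plan in oxidation-state economy and in safety of the geranyl group, while the chosen plan is better in that its stereocentre never sits next to an ynone. On step economy the alternative equals the chosen plan in longest linear sequence and is about one step shorter overall if A3 is bought.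

Alternative 2: The cut is the C–O bond at the carbinol carbon. The stereocentre would be made last, by reagent control, on the achiral dihydrochalcone 1-[4-(geranyloxy)-2-hydroxyphenyl]-3-[4-(tert-butyldimethylsilyloxy)phenyl]propan-1-one A5.
- Forward key step: two equivalents of NaN(SiMe3)2 would give the phenoxide–enolate dianion of A5, which would attack the electrophilic oxygen of enantiopure (camphorsulfonyl)oxaziridine A6. A6 is drawn as the levorotatory antipode, which analogy with Z-enolates of simple aryl alkyl ketones suggests for R. The product would be the ring B silyl ether of the target, (2R)-1-[4-(geranyloxy)-2-hydroxyphenyl]-2-hydroxy-3-[4-(tert-butyldimethylsilyloxy)phenyl]propan-1-one A4, and A4 needs only desilylation.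
- In favour: the skeleton of A5 comes from aldol condensation and conjugate reduction, no chiral-pool material is needed, the sequence is short, and no ring A oxidation-state change is required. The oxaziridine A6 should not transfer oxygen to isolated alkenes at low temperature.
- Against: the selectivity depends on the geometry and aggregation of a dianion for which close models are lacking. The alkoxide of A4 would sit in a strongly basic medium in which α-ketols racemise or are oxidised further. The conjugate reduction towards A5 must spare two trisubstituted alkenes. The correct antipode of A6 can only be chosen by analogy.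
- Comparison: on structure the two plans are equal, both being convergent and both ending with the complete ring A pattern. On mechanism the chosen plan is better in stereocontrol: its configuration is carried in from an amino acid, whereas an incomplete enantiomeric excess in A4 would be hard to upgrade on a non-crystalline geranyl ether. On step economy the alternative is clearly better (about five steps against eight).

Alternative 3: The cut is the bond between the benzylic CH2 and ring B.
- Forward key step: 4-(tert-butyldimethylsilyloxy)phenylboronic acid A9 would transmetallate to a monovalent rhodium catalyst, for example [Rh(cod)OH]2 with an enantiopure diphosphine. The aryl–rhodium species derived from A9 would add to the terminal carbon of the 2-silyloxy enone 1-[2-(tert-butyldimethylsilyloxy)-4-(geranyloxy)phenyl]-2-(tert-butyldimethylsilyloxy)prop-2-en-1-one A8. The rhodium enolate would then be protonated on one face to give the tris-silyl ether of the target, (2R)-2-(tert-butyldimethylsilyloxy)-1-[2-(tert-butyldimethylsilyloxy)-4-(geranyloxy)phenyl]-3-[4-(tert-butyldimethylsilyloxy)phenyl]propan-1-one A7. A7 is 19 with one more silyl group, and global desilylation would follow.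
- In favour: the method is catalytic, either enantiomer is accessible, the aqueous conditions should tolerate isolated alkenes, A9 is a simple and stable coupling partner, and the endgame is that of the chosen plan.
- Against: the stereocentre is set in the protonation, not in the C–C bond formation. Enantioselective protonation of rhodium enolates is established mainly for α-amido and α-alkyl acrylates, not for α-silyloxy vinyl ketones. A8 is a polymerisable vinyl ketone that needs several steps of ring A chemistry, including the selective geranylation that the chosen plan avoids. A7 would remain in contact with base and water, so its configuration could erode.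
- Comparison: on structure the alternative is equal in endgame and in compatibility with the geranyl group, but it needs ring A with its ether in place before the key step, which the chosen plan obtains by construction. On mechanism the alternative is better in flexibility of absolute configuration and weaker in certainty of the stereochemical outcome. On step economy it is not better, since A8 should cost about as many steps as 14.

Key step: step 5

## Remarks before the steps

- Abbreviations: geranyl = (2E)-3,7-dimethylocta-2,6-dien-1-yl; TBS = tert-butyldimethylsilyl; TES = triethylsilyl.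
- Ring mapping: C1(=O), C3(O-geranyl) and C6 of 4 become C2, C4 and C1 of ring A, which reproduces the 1,2,4 pattern of 20. The ring numbering of 4 is kept in the names of 14 to 18.
- Configuration: the carbinol carbon is R in 5, 8, 10, 11, 13, 14, 16, 19 and 20, because the ligand ranking (N or O > carbonyl-type carbon > benzylic carbon > H) never changes.
- Assumption: 14 is a set of rapidly interconverting keto–enol tautomers and is drawn as the ring enol. 16 forms as both C6 epimers, which is immaterial because C6 becomes trigonal in step 7.
- Design choices within the disconnection: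
  - (a) Amidation precedes silylation, so no silyl ester has to be cleaved.
  - (b) The cheap enolate is used in twofold excess with no free amide base left.
  - (c) The selenium electrophile is an N–Se reagent that does not add to alkenes, and the selenide is oxidised with a peracid at −78 °C, with an amine trap added before warming.
  - (d) The final desilylation uses pyridine-buffered HF instead of a basic fluoride source.

## Route

Step 1
Reactants: 1 cyclohexane-1,3-dione; 2 geraniol
Product: 4 3-(geranyloxy)cyclohex-2-en-1-one, via (geranyloxy)triphenylphosphonium enolate salt 3 (not isolated)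
Conditions: PPh3, DIAD, THF, 0 °C to rt
Reagents that add atoms: none
Why: Mitsunobu reaction: the acidic dione protonates the betaine, the primary allylic alcohol is activated as oxyphosphonium ion 3 and is displaced in an SN2 sense by the enolate oxygen; cyclic 1,3-diones react on oxygen under these neutral conditions, which also spare the acid-sensitive allylic alcohol and leave the E alkene untouched.

Step 2
Reactants: 5 D-tyrosine
Product: 8 (2R)-2-hydroxy-3-(4-hydroxyphenyl)propanoic acid, via diazonium carboxylate 6 (not isolated), via alpha-lactone 7 (not isolated)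
Conditions: NaNO2, 1 M H2SO4 (aq), 0 °C to rt
Reagents that add atoms: water, O
Why: Diazotisation of an α-amino acid with neighbouring carboxylate participation: loss of N2 from 6 with inversion gives α-lactone 7, which water opens at the α-carbon with a second inversion, so the R configuration of 5 is retained in 8; cold dilute acid limits C-nitrosation of the phenol ring.

Step 3
Reactants: 8 (2R)-2-hydroxy-3-(4-hydroxyphenyl)propanoic acid
Product: 10 (2R)-2-hydroxy-3-(4-hydroxyphenyl)-N-methoxy-N-methylpropanamide, via benzotriazolyl ester 9 (not isolated)
Conditions: MeNHOMe·HCl, EDC·HCl, HOBt, N-methylmorpholine, DMF, 0 °C to rt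
Reagents that add atoms: N,O-dimethylhydroxylamine hydrochloride, CNOC.Cl
Why: Carbodiimide/HOBt amidation: the carboxylate is activated as ester 9 and captured by the amine much faster than by the secondary alcohol or the phenol, so no hydroxyl protection is needed; an α-hydroxy acid cannot racemise through an oxazolone, so the stereocentre is safe.

Step 4
Reactants: 10 (2R)-2-hydroxy-3-(4-hydroxyphenyl)-N-methoxy-N-methylpropanamide
Product: 11 (2R)-2-(TBS-oxy)-3-[4-(TBS-oxy)phenyl]-N-methoxy-N-methylpropanamide
Conditions: TBSCl (2.5 equiv), imidazole, DMF, rt
Reagents that add atoms: tert-butyldimethylsilyl chloride, CC(C)(C)[Si](C)(C)Cl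
Why: Imidazole-promoted silylation of a phenol and a secondary alcohol; placing it after amidation avoids a silyl ester, and the stereocentre is not involved.

Step 5
Reactants: 4 3-(geranyloxy)cyclohex-2-en-1-one; 11 (2R)-2-(TBS-oxy)-3-[4-(TBS-oxy)phenyl]-N-methoxy-N-methylpropanamide
Product: 14 6-[(2R)-2-(TBS-oxy)-3-[4-(TBS-oxy)phenyl]propanoyl]-3-(geranyloxy)cyclohex-2-en-1-one as its ring enol, via lithium enolate 12 (not isolated), via chelated tetrahedral adduct 13 (not isolated)
Conditions: LiN(i-Pr)2 (2.0 equiv), 4 (2.05 equiv), THF, −78 °C; 11 (1.0 equiv), −78 to −20 °C; AcOH, −78 °C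
Reagents that add atoms: none
Why: LiN(i-Pr)2 removes a proton from C6 of 4 under kinetic control (the γ protons at C4 are reached only under equilibrating conditions) and gives the cross-conjugated enolate 12. Its carbon end adds to the amide carbonyl of 11, and the lithium alkoxide 13 is held as a five-membered N-methoxy chelate, so it neither collapses nor is acylated again; acetic acid at low temperature then releases N,O-dimethylhydroxylamine and the β-diketone 14, stabilised as its hydrogen-bonded enol. The closest known reaction type is the Claisen-type C-acylation of ketone lithium enolates with N-methoxy-N-methylamides, combined with the established α′-functionalisation of kinetic enolates of 3-alkoxycyclohex-2-enones. One C–C bond (C6 to the ketone carbon) forms, no ring closes, and no new stereocentre survives, since C6 is trigonal in the enol and the hemiaminal carbon of 13 is lost. The step needs C6 over C4 selectivity (deprotonation at −78 °C, ketone added to the base), carbon over oxygen acylation (lithium counter-ion and a chelating amide in place of an acyl halide) and integrity of the R centre. The R centre is secure because the enolate is far too weak a base to deprotonate an amide α-carbon, no free amide base remains (4 in slight excess over the base), the carbinol carbon of 13 is not next to a carbonyl, and in 14 enolisation is drawn into the β-diketone, away from the stereocentre. Two equivalents of the cheap enolate are used so that any 14 formed by premature collapse is simply deprotonated without stalling the reaction; surplus 4 is recovered.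

Step 6
Reactants: 14 6-acyl-3-(geranyloxy)cyclohex-2-en-1-one (ring enol)
Product: 16 6-acyl-3-(geranyloxy)-6-(phenylselanyl)cyclohex-2-en-1-one (acyl as in 14; both C6 epimers), via sodium enolate 15 (not isolated)
Conditions: NaH (1.0 equiv), THF, 0 °C; N-(phenylseleno)phthalimide, −78 to 0 °C; aq NH4Cl
Reagents that add atoms: N-(phenylseleno)phthalimide, O=C1N([Se]c2ccccc2)C(=O)c2ccccc21
Why: α-Selenenylation of a stabilised β-diketone enolate: NaH removes only the enol proton, and enolate 15 attacks selenium through its central carbon C6; the N–Se reagent, unlike PhSeCl or PhSeBr, does not add to unactivated alkenes without acid, which protects the geranyl group; the new C6 centre forms as both epimers and is destroyed in step 7.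

Step 7
Reactants: 16 6-acyl-3-(geranyloxy)-6-(phenylselanyl)cyclohex-2-en-1-one
Product: 19 (2R)-2-(TBS-oxy)-3-[4-(TBS-oxy)phenyl]-1-[4-(geranyloxy)-2-hydroxyphenyl]propan-1-one, via selenoxide 17 (not isolated), via cyclohexa-2,5-dienone 18 (not isolated)
Conditions: mCPBA (1.05 equiv), CH2Cl2, −78 °C; i-Pr2NH (3 equiv), −78 °C to rt
Reagents that add atoms: none
Why: Selenoxide syn-elimination (Reich type): the peracid oxidises selenium at −78 °C much faster than it epoxidises a trisubstituted alkene, selenoxide 17 eliminates through a five-membered transition state towards C5–H (the only β-hydrogen) on warming, and the cross-conjugated dienone 18 tautomerises (C4–H to oxygen) to phenol 19, driven by aromatisation; the secondary amine traps benzeneselenenic acid before it can add to the geranyl alkenes and catalyses the tautomerisation.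

Step 8
Reactants: 19 (2R)-2-(TBS-oxy)-3-[4-(TBS-oxy)phenyl]-1-[4-(geranyloxy)-2-hydroxyphenyl]propan-1-one
Product: 20 (2R)-1-[4-(geranyloxy)-2-hydroxyphenyl]-2-hydroxy-3-(4-hydroxyphenyl)propan-1-one
Conditions: HF·pyridine, pyridine, THF, 0 °C to rt
Reagents that add atoms: none
Why: Fluoride-mediated cleavage of the aryl and the secondary alkyl silyl ether; the pyridine-buffered medium is not basic enough to enolise the α-ketol (no racemisation, no acyloin shift) and not acidic enough to ionise the geranyl ether, and the chelated ring A phenol is unaffected.

## Compound list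

1 | cyclohexane-1,3-dione | O=C1CCCC(=O)C1 | starting material
2 | geraniol, (2E)-3,7-dimethylocta-2,6-dien-1-ol | CC(C)=CCC/C(C)=C/CO | starting material
3 | (geranyloxy)triphenylphosphonium 3-oxocyclohex-1-en-1-olate (ion pair) | CC(C)=CCC/C(C)=C/CO[P+](c1ccccc1)(c1ccccc1)c1ccccc1.O=C1CCCC([O-])=C1 | intermediate (not isolated)
4 | 3-(geranyloxy)cyclohex-2-en-1-one | CC(C)=CCC/C(C)=C/COC1=CC(=O)CCC1 | intermediate
5 | D-tyrosine, (2R)-2-amino-3-(4-hydroxyphenyl)propanoic acid | N[C@H](Cc1ccc(O)cc1)C(=O)O | starting material
6 | (2R)-2-diazonio-3-(4-hydroxyphenyl)propanoate | N#[N+][C@H](Cc1ccc(O)cc1)C(=O)[O-] | intermediate (not isolated)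
7 | (3S)-3-(4-hydroxybenzyl)oxiran-2-one | O=C1O[C@H]1Cc1ccc(O)cc1 | intermediate (not isolated)
8 | (2R)-2-hydroxy-3-(4-hydroxyphenyl)propanoic acid | O[C@H](Cc1ccc(O)cc1)C(=O)O | intermediate
9 | 1H-benzotriazol-1-yl (2R)-2-hydroxy-3-(4-hydroxyphenyl)propanoate | O=C(On1nnc2ccccc21)[C@H](O)Cc1ccc(O)cc1 | intermediate (not isolated)
10 | (2R)-2-hydroxy-3-(4-hydroxyphenyl)-N-methoxy-N-methylpropanamide | CON(C)C(=O)[C@H](O)Cc1ccc(O)cc1 | intermediate
11 | (2R)-2-(tert-butyldimethylsilyloxy)-3-[4-(tert-butyldimethylsilyloxy)phenyl]-N-methoxy-N-methylpropanamide | CON(C)C(=O)[C@H](O[Si](C)(C)C(C)(C)C)Cc1ccc(O[Si](C)(C)C(C)(C)C)cc1 | intermediate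
12 | lithium 5-(geranyloxy)cyclohexa-1,5-dien-1-olate (C1–C6 enolate of 4) | CC(C)=CCC/C(C)=C/COC1=CC([O-])=CCC1.[Li+] | intermediate (not isolated)
13 | lithium (2R)-2-(tert-butyldimethylsilyloxy)-3-[4-(tert-butyldimethylsilyloxy)phenyl]-1-[4-(geranyloxy)-2-oxocyclohex-3-en-1-yl]-1-[methoxy(methyl)amino]propan-1-olate (epimers at the two new centres) | CC(C)=CCC/C(C)=C/COC1=CC(=O)C(CC1)C([O-])(N(C)OC)[C@H](O[Si](C)(C)C(C)(C)C)Cc1ccc(O[Si](C)(C)C(C)(C)C)cc1.[Li+] | intermediate (not isolated)
14 | (2R)-2-(tert-butyldimethylsilyloxy)-3-[4-(tert-butyldimethylsilyloxy)phenyl]-1-[4-(geranyloxy)-2-hydroxycyclohexa-1,3-dien-1-yl]propan-1-one (ring enol of the 6-acyl-3-geranyloxycyclohex-2-en-1-one) | CC(C)=CCC/C(C)=C/COC1=CC(O)=C(CC1)C(=O)[C@H](O[Si](C)(C)C(C)(C)C)Cc1ccc(O[Si](C)(C)C(C)(C)C)cc1 | intermediate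
15 | sodium 2-[(2R)-2-(tert-butyldimethylsilyloxy)-3-[4-(tert-butyldimethylsilyloxy)phenyl]propanoyl]-5-(geranyloxy)cyclohexa-1,5-dien-1-olate | CC(C)=CCC/C(C)=C/COC1=CC([O-])=C(CC1)C(=O)[C@H](O[Si](C)(C)C(C)(C)C)Cc1ccc(O[Si](C)(C)C(C)(C)C)cc1.[Na+] | intermediate (not isolated)
16 | 6-[(2R)-2-(tert-butyldimethylsilyloxy)-3-[4-(tert-butyldimethylsilyloxy)phenyl]propanoyl]-3-(geranyloxy)-6-(phenylselanyl)cyclohex-2-en-1-one (both C6 epimers) | CC(C)=CCC/C(C)=C/COC1=CC(=O)C(CC1)([Se]c1ccccc1)C(=O)[C@H](O[Si](C)(C)C(C)(C)C)Cc1ccc(O[Si](C)(C)C(C)(C)C)cc1 | intermediate
17 | 6-(benzeneseleninyl)-6-[(2R)-2-(tert-butyldimethylsilyloxy)-3-[4-(tert-butyldimethylsilyloxy)phenyl]propanoyl]-3-(geranyloxy)cyclohex-2-en-1-one (stereoisomers at C6 and Se) | CC(C)=CCC/C(C)=C/COC1=CC(=O)C(CC1)([Se](=O)c1ccccc1)C(=O)[C@H](O[Si](C)(C)C(C)(C)C)Cc1ccc(O[Si](C)(C)C(C)(C)C)cc1 | intermediate (not isolated)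
18 | 6-[(2R)-2-(tert-butyldimethylsilyloxy)-3-[4-(tert-butyldimethylsilyloxy)phenyl]propanoyl]-3-(geranyloxy)cyclohexa-2,5-dien-1-one | CC(C)=CCC/C(C)=C/COC1=CC(=O)C(=CC1)C(=O)[C@H](O[Si](C)(C)C(C)(C)C)Cc1ccc(O[Si](C)(C)C(C)(C)C)cc1 | intermediate (not isolated)
19 | (2R)-2-(tert-butyldimethylsilyloxy)-3-[4-(tert-butyldimethylsilyloxy)phenyl]-1-[4-(geranyloxy)-2-hydroxyphenyl]propan-1-one | CC(C)=CCC/C(C)=C/COc1ccc(C(=O)[C@H](O[Si](C)(C)C(C)(C)C)Cc2ccc(O[Si](C)(C)C(C)(C)C)cc2)c(O)c1 | intermediate
20 | (2R)-1-[4-(geranyloxy)-2-hydroxyphenyl]-2-hydroxy-3-(4-hydroxyphenyl)propan-1-one (CNP0159413.1) | CC(C)=CCC/C(C)=C/COc1ccc(C(=O)[C@H](O)Cc2ccc(O)cc2)c(O)c1 | target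

## Step count and least certain steps

Total: 8 steps. Longest linear sequence: 7 steps (5 to 20 through steps 2–8); step 1 is the one-step branch to 4.

Step 5 (key step). The most likely failure is sluggish addition of the stabilised enolate to the hindered, α-branched amide at the temperature that keeps the kinetic enolate intact. On warming, proton transfer to the extended C4 dienolate, self-condensation of 4, or premature collapse of 13 followed by O-acylation could then compete.
Fallback (aldol addition and oxidation instead of acylation): from 11, reduction with i-Bu2AlH (THF, −78 °C) gives (2R)-2-(tert-butyldimethylsilyloxy)-3-[4-(tert-butyldimethylsilyloxy)phenyl]propanal F1, used at once and cold to protect its α-centre. Aldol addition of enolate 12 at −78 °C, which is fast and irreversible for an aldehyde, gives 6-[(2R)-2-(tert-butyldimethylsilyloxy)-3-[4-(tert-butyldimethylsilyloxy)phenyl]-1-hydroxypropyl]-3-(geranyloxy)cyclohex-2-en-1-one F2 as a mixture of epimers. Oxidation with Dess–Martin periodinane (NaHCO3, CH2Cl2) converges on 14, where the route is rejoined.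

Step 6. The most likely failure is competition of the geranyl alkenes with the enolate carbon for the selenium electrophile. The second risk is loss of the new substituent by nucleophilic attack at selenium or retro-Claisen cleavage of the now non-enolisable β-diketone during work-up.
Fallback (sulfur in place of selenium, with a reagent inert to alkenes and a thermal elimination): from 14, the sodium enolate 15 is sulfenylated with S-phenyl benzenethiosulfonate to give 6-[(2R)-2-(tert-butyldimethylsilyloxy)-3-[4-(tert-butyldimethylsilyloxy)phenyl]propanoyl]-3-(geranyloxy)-6-(phenylsulfanyl)cyclohex-2-en-1-one F3. mCPBA at −78 °C gives the corresponding 6-(benzenesulfinyl) compound F4. Warming in toluene (50–80 °C) with trimethyl phosphite as sulfenic acid trap should bring about syn-elimination to 18 and tautomerisation. The route is rejoined at 19.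

Step 7. The most likely failure is oxidation of the trisubstituted alkenes by excess peracid or by peroxyseleninic species, or hydroxyselenation by selenenic acid, before elimination and trapping are complete.
Fallback (oxidant-free, one-flask dehydrogenation of the Mukaiyama type): from 14, the enolate is treated with N-tert-butylbenzenesulfinimidoyl chloride (THF, −78 °C to rt) to give 6-[(2R)-2-(tert-butyldimethylsilyloxy)-3-[4-(tert-butyldimethylsilyloxy)phenyl]propanoyl]-6-(N-tert-butyl-S-phenylsulfinimidoyl)-3-(geranyloxy)cyclohex-2-en-1-one F5. Its nitrogen removes the C5 proton intramolecularly, giving 18 and then its phenol tautomer. The route is rejoined at 19.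

Step 8. The most likely failure is slow cleavage of the hindered secondary silyl ether next to the ketone. Long exposure would then allow erosion of configuration through enolisation of the liberated α-ketol, or attack of acid on the geranyl alkenes.
Fallback (more labile protecting group and solvolytic instead of fluoride cleavage): from 10, TESCl/imidazole gives (2R)-N-methoxy-N-methyl-2-(triethylsilyloxy)-3-[4-(triethylsilyloxy)phenyl]propanamide F6. Acylation of 12 as in step 5 gives 6-[(2R)-2-(triethylsilyloxy)-3-[4-(triethylsilyloxy)phenyl]propanoyl]-3-(geranyloxy)cyclohex-2-en-1-one F7. Selenenylation as in step 6 gives 6-[(2R)-2-(triethylsilyloxy)-3-[4-(triethylsilyloxy)phenyl]propanoyl]-3-(geranyloxy)-6-(phenylselanyl)cyclohex-2-en-1-one F8. Oxidation–elimination as in step 7 gives (2R)-2-(triethylsilyloxy)-3-[4-(triethylsilyloxy)phenyl]-1-[4-(geranyloxy)-2-hydroxyphenyl]propan-1-one F9. Both triethylsilyl ethers are then solvolysed with AcOH/THF/H2O at rt, a medium without fluoride or base. The route is rejoined at 20.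

Step 1. The most likely failure is alkylation at C2 of the dione or allylic transposition of the geranyl unit in competition with O-alkylation.
Fallback (addition–elimination in place of alcohol activation): from 1, oxalyl chloride with catalytic DMF (CH2Cl2) gives 3-chlorocyclohex-2-en-1-one F10. The sodium alkoxide of 2 (NaH, THF, 0 °C to rt) then displaces chloride by conjugate addition–elimination. The C–O bond is formed at the ring carbon, so neither C-alkylation nor transposition is possible. The route is rejoined at 4.

## Further compounds

F1 | step 5 | (2R)-2-(tert-butyldimethylsilyloxy)-3-[4-(tert-butyldimethylsilyloxy)phenyl]propanal | O=C[C@H](O[Si](C)(C)C(C)(C)C)Cc1ccc(O[Si](C)(C)C(C)(C)C)cc1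
F2 | step 5 | 6-[(2R)-2-(tert-butyldimethylsilyloxy)-3-[4-(tert-butyldimethylsilyloxy)phenyl]-1-hydroxypropyl]-3-(geranyloxy)cyclohex-2-en-1-one (epimers at C6 and at the new carbinol) | CC(C)=CCC/C(C)=C/COC1=CC(=O)C(CC1)C(O)[C@H](O[Si](C)(C)C(C)(C)C)Cc1ccc(O[Si](C)(C)C(C)(C)C)cc1
F3 | step 6 | 6-[(2R)-2-(tert-butyldimethylsilyloxy)-3-[4-(tert-butyldimethylsilyloxy)phenyl]propanoyl]-3-(geranyloxy)-6-(phenylsulfanyl)cyclohex-2-en-1-one (both C6 epimers) | CC(C)=CCC/C(C)=C/COC1=CC(=O)C(CC1)(Sc1ccccc1)C(=O)[C@H](O[Si](C)(C)C(C)(C)C)Cc1ccc(O[Si](C)(C)C(C)(C)C)cc1
F4 | step 6 | 6-(benzenesulfinyl)-6-[(2R)-2-(tert-butyldimethylsilyloxy)-3-[4-(tert-butyldimethylsilyloxy)phenyl]propanoyl]-3-(geranyloxy)cyclohex-2-en-1-one (stereoisomers at C6 and S) | CC(C)=CCC/C(C)=C/COC1=CC(=O)C(CC1)(S(=O)c1ccccc1)C(=O)[C@H](O[Si](C)(C)C(C)(C)C)Cc1ccc(O[Si](C)(C)C(C)(C)C)cc1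
F5 | step 7 | 6-[(2R)-2-(tert-butyldimethylsilyloxy)-3-[4-(tert-butyldimethylsilyloxy)phenyl]propanoyl]-6-(N-tert-butyl-S-phenylsulfinimidoyl)-3-(geranyloxy)cyclohex-2-en-1-one (stereoisomers at C6 and S) | CC(C)=CCC/C(C)=C/COC1=CC(=O)C(CC1)(S(=NC(C)(C)C)c1ccccc1)C(=O)[C@H](O[Si](C)(C)C(C)(C)C)Cc1ccc(O[Si](C)(C)C(C)(C)C)cc1
F6 | step 8 | (2R)-N-methoxy-N-methyl-2-(triethylsilyloxy)-3-[4-(triethylsilyloxy)phenyl]propanamide | CON(C)C(=O)[C@H](O[Si](CC)(CC)CC)Cc1ccc(O[Si](CC)(CC)CC)cc1
F7 | step 8 | 6-[(2R)-2-(triethylsilyloxy)-3-[4-(triethylsilyloxy)phenyl]propanoyl]-3-(geranyloxy)cyclohex-2-en-1-one (ring enol) | CC(C)=CCC/C(C)=C/COC1=CC(O)=C(CC1)C(=O)[C@H](O[Si](CC)(CC)CC)Cc1ccc(O[Si](CC)(CC)CC)cc1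
F8 | step 8 | 6-[(2R)-2-(triethylsilyloxy)-3-[4-(triethylsilyloxy)phenyl]propanoyl]-3-(geranyloxy)-6-(phenylselanyl)cyclohex-2-en-1-one (both C6 epimers) | CC(C)=CCC/C(C)=C/COC1=CC(=O)C(CC1)([Se]c1ccccc1)C(=O)[C@H](O[Si](CC)(CC)CC)Cc1ccc(O[Si](CC)(CC)CC)cc1
F9 | step 8 | (2R)-2-(triethylsilyloxy)-3-[4-(triethylsilyloxy)phenyl]-1-[4-(geranyloxy)-2-hydroxyphenyl]propan-1-one | CC(C)=CCC/C(C)=C/COc1ccc(C(=O)[C@H](O[Si](CC)(CC)CC)Cc2ccc(O[Si](CC)(CC)CC)cc2)c(O)c1
F10 | step 1 | 3-chlorocyclohex-2-en-1-one | O=C1C=C(Cl)CCC1
A1 | alternative 1 | (2R)-2-(tert-butyldimethylsilyloxy)-3-[4-(tert-butyldimethylsilyloxy)phenyl]-1-(2,4-dihydroxyphenyl)propan-1-one | O=C(c1ccc(O)cc1O)[C@H](O[Si](C)(C)C(C)(C)C)Cc1ccc(O[Si](C)(C)C(C)(C)C)cc1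
A2 | alternative 1 | (4R)-4-(tert-butyldimethylsilyloxy)-5-[4-(tert-butyldimethylsilyloxy)phenyl]pent-1-yn-3-one | C#CC(=O)[C@H](O[Si](C)(C)C(C)(C)C)Cc1ccc(O[Si](C)(C)C(C)(C)C)cc1
A3 | alternative 1 | 1-methoxy-1,3-bis(trimethylsilyloxy)buta-1,3-diene (geometry at C1=C2 immaterial) | COC(O[Si](C)(C)C)=CC(=C)O[Si](C)(C)C
A4 | alternative 2 | (2R)-1-[4-(geranyloxy)-2-hydroxyphenyl]-2-hydroxy-3-[4-(tert-butyldimethylsilyloxy)phenyl]propan-1-one | CC(C)=CCC/C(C)=C/COc1ccc(C(=O)[C@H](O)Cc2ccc(O[Si](C)(C)C(C)(C)C)cc2)c(O)c1
A5 | alternative 2 | 1-[4-(geranyloxy)-2-hydroxyphenyl]-3-[4-(tert-butyldimethylsilyloxy)phenyl]propan-1-one | CC(C)=CCC/C(C)=C/COc1ccc(C(=O)CCc2ccc(O[Si](C)(C)C(C)(C)C)cc2)c(O)c1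
A6 | alternative 2 | (camphorsulfonyl)oxaziridine, levorotatory antipode, oxaziridine oxygen endo | CC1(C)[C@H]2CC[C@@]13CS(=O)(=O)N4O[C@]34C2
A7 | alternative 3 | (2R)-2-(tert-butyldimethylsilyloxy)-1-[2-(tert-butyldimethylsilyloxy)-4-(geranyloxy)phenyl]-3-[4-(tert-butyldimethylsilyloxy)phenyl]propan-1-one | CC(C)=CCC/C(C)=C/COc1ccc(C(=O)[C@H](O[Si](C)(C)C(C)(C)C)Cc2ccc(O[Si](C)(C)C(C)(C)C)cc2)c(O[Si](C)(C)C(C)(C)C)c1
A8 | alternative 3 | 1-[2-(tert-butyldimethylsilyloxy)-4-(geranyloxy)phenyl]-2-(tert-butyldimethylsilyloxy)prop-2-en-1-one | CC(C)=CCC/C(C)=C/COc1ccc(C(=O)C(=C)O[Si](C)(C)C(C)(C)C)c(O[Si](C)(C)C(C)(C)C)c1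
A9 | alternative 3 | 4-(tert-butyldimethylsilyloxy)phenylboronic acid | CC(C)(C)[Si](C)(C)Oc1ccc(B(O)O)cc1
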